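## The problem

The target is a germacrane: a ten-membered carbocycle (C1–C10) with an E-trisubstituted olefin (C1=C10, methyl on C10), a trans-substituted oxirane (C4–C5, methyl on C4) and four contiguous stereogenic carbons, C6 (acetate), C7 (isopropyl), C8 (tiglate) and C9 (free hydroxyl). A synthesis must close a medium ring, set six stereocentres, fix the geometry of two trisubstituted double bonds (one ends as the oxirane) and tell three secondary oxygens apart. The C6–C9 tetrad is best set on a small rigid ring. Once it is in place, C6 can control C4 and C5: an allylic C6 hydroxyl next to an olefin whose C4 methyl is cis to C6 directs epoxidation to one face through 1,3-allylic strain. The sensitive parts are the oxirane (opened transannularly by C1=C10 under acid), the 1(10),4-diene before it (acid-induced cyclisation, Cope rearrangement to a divinylcyclohexane on heating) and the tiglate, which is cis-vicinal to the free C9 hydroxyl and can migrate under base. The enabling feature is that C1=C10 and C4=C5 are the ends of a 1,5-diene joined through C2–C3, while C5 and C10 are joined the other way round by C6–C9. Reconnecting C5 to C10 and cutting C2–C3 gives a cyclohexane (C5–C10) with vinyl and oxygen on C10 and isopropenyl on C5, the substrate of an oxy-Cope ring expansion.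

## Retrosynthesis

**End game (32 back to 29).** The C9 ether, the C6 acetate and the two C–O bonds of the oxirane are removed in turn (32 ← 31 ← 30 ← 29). The oxirane has to come after ring formation because C4 and C5 are olefinic termini of the ring-forming step. Using the free C6 hydroxyl of 29 to direct it, with C9 still masked, avoids epoxidation of C1=C10. The precursor 29 has one defined olefin in place of two stereocentres. The forward epoxidation must be face-selective, and the last deprotection must be neither acidic nor basic.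

**Esters and C10 methyl (29 back to 24).** The C8–O acyl bond is cut to tiglic acid 27 and alcohol 26, and the C10–CH3 bond of 25 is cut to enol triflate 24. The triflate is the direct trapping product of the ring-expansion enolate, so C10 needs no extra carbon before the key step. Carrying the methyl through the rearrangement is not possible, since C10 must bear the oxygen. The forward steps need a cross-coupling with retention of geometry at or below room temperature and removal of the C8 ether in the presence of the C9 ether.

**Key disconnection (24 back to 21).** C2–C3 is cut and C5–C10 re-formed, giving trans-1-vinyl-2-isopropenylcyclohexanol 21. Against end-to-end closures of the ten-membered ring, this cut needs no dilution and takes both olefin geometries from a chair transition state. The precursor is a chair cyclohexane on which all four stereocentres of the tetrad can be set by ring rules. The forward reaction needs vinyl and isopropenyl trans, and an enolate that is trapped before it equilibrates.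

**C10–vinyl bond (21 back to 19 and 20).** Cutting this bond gives ketone 19 and vinylmagnesium bromide 20. The alternative order (vinyl first, isopropenyl second through an epoxide) leads to the cis-dialkenyl isomer, because both nucleophiles would enter anti to the same oxirane. The forward addition must come from the α face, anti to both flanking substituents.

**C5–isopropenyl bond and C6 oxygen (19 back to 14 and 15, then to 9).** Cutting C5–C(isopropenyl) leads to α-epoxide 14 and isopropenylmagnesium bromide 15; trans-diaxial opening sets C5 and C6 together. α-Alkenylation of a C10 ketone or aldol/dehydration would not deliver the C6 oxygen. The oxirane must lie syn to the C7 isopropyl group, which no reagent chooses unaided, so it is placed by a C10 α-hydroxyl (12 → 13). That alcohol comes from enone 9 by reduction to the β-alcohol 10 and inversion. C10 stays at the alcohol level during the opening because epoxy ketones are reduced by cuprates; a temporary silyl ether keeps C10 and C6 distinguishable.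

**Unsaturation and ether pattern (9 back to 5).** Enone 9 comes from ketone 7 by dehydrogenation on the C5 side, and 7 from diol 5 by two different etherifications (6, then 7). The dihydroxylation has to precede the isopropenyl group, which would compete for OsO4. C8 and C9 need ethers, not silyl groups, because both are close to the C10 alkoxide of the key step. The forward steps need regioselective alkylation of a cis-diol and regioselective enolisation.

**Diol and first stereocentre (5 back to 1).** Diol 5 comes from (S)-cryptone 4 by syn-dihydroxylation anti to the isopropyl group, and 4 from achiral 4-isopropylcyclohexanone 1 by desymmetrising enolisation (3) and Saegusa–Ito oxidation. All later centres are derived from C7.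

## Roads not taken

**Alternative 1:** The cut is C8–C9. SmI2 would reduce the C9 enal and the C8 aldehyde of seco-dialdehyde A1 to ketyls whose coupling closes the ten-membered ring and creates both carbinol centres of diol A2.
- Merits: the step is convergent, makes two stereocentres and the ring at once, and lets the acetate and the oxirane be installed on an open chain with few protecting-group exchanges. In step economy it is better than the chosen plan.
- Weak points: the ten-membered closure is entropically costly and needs high dilution. The cis sense and the absolute sense of the new diol rest on an untested medium-ring ketyl coupling. The enal ketyl can also couple through C1. The C8 aldehyde is α-branched and epimerisable. A2 still needs C8-selective tigloylation beside a free C9 hydroxyl.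
- Comparison: the chosen plan sets against this a ring formation without dilution, a cis-diol made by a reliable dihydroxylation on a six-membered ring, and C8/C9 told apart before the ring is expanded.

**Alternative 2:** The cut is again C5–C10, but by light. Irradiation of trans-fused hexalin A3 would open ring A by a conrotatory 6π process to triene A4.
- Merits: both ring methyl groups are present from the start, both trisubstituted olefins are formed with E geometry in one symmetry-controlled step, and no cross-coupling is needed. In that respect it is more direct than the triflate detour.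
- Weak points: A3 needs an angular methyl at C10 next to the C9 oxygen on a trans-fused diene. A4 carries an extra C2=C3 Z-olefin in a conjugated triene, which has to be reduced selectively. The photoreaction gives photostationary mixtures, and such trienes undergo thermal hydrogen shifts and reclosure.
- Comparison: the chosen plan gives the isolated 1,5-diene directly in a ground-state process made irreversible by enolate formation, at the price of a longer protecting-group sequence.

**Alternative 3:** The cut is the C1–C6 bond of a bicyclic epoxy ketone. Tosylhydrazone formation from epoxy octalone A5 and Eschenmoser–Tanabe fragmentation would give cyclodecynone A6.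
- Merits: the fragmentation is dependable, needs no dilution, and the bicyclic precursor allows ring-controlled stereochemistry at C7–C9. As a ring-forming step it is as reliable as the one chosen.
- Weak points: A6 is far from the target. The alkyne must become an E-olefin with methyl regioselectively on C10. The C6 ketone must be reduced with face control on a flexible ring, next to an epimerisable C7. The C4/C5 acetonide must be turned into the oxirane at a tertiary centre.
- Comparison: in the chosen plan the olefin geometry, the C10 handle and the C6 configuration are all in hand when the ring is formed.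

Key step: step 15

Remark on numbering and faces: locants are those of the target throughout (the six-membered ring is C5–C10; the carbonyl carbon of 1 is C10, the isopropyl-bearing carbon C7); β is the ring face of the C8 and C9 oxygens, α the face of the C7 isopropyl group.

Remark on step 1: by analogy with 4-tert-butylcyclohexanone, the (S,S)-amide is taken to give the (R)-silyl enol ether; if the sense proves opposite, the (R,R)-amine is used.

## Route

Step 1
Reactants: 1 4-isopropylcyclohexanone
Product: 3 (R)-4-isopropyl-1-(trimethylsilyloxy)cyclohex-1-ene, via lithium enolate 2 (not isolated)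
Conditions: LiN[(S)-CH(Me)Ph]2 (from the amine and n-BuLi), Me3SiCl present from the start, THF, −78 °C
Reagents that add atoms: chlorotrimethylsilane, C[Si](C)(C)Cl
Why: Desymmetrising enolisation by a C2-symmetric chiral lithium amide with in situ silylation; the choice between the two enantiotopic α-methylene groups fixes C7, and selectivity should be high but not complete, so crystalline diol 5 is a point for enrichment.

Step 2
Reactants: 3 (R)-4-isopropyl-1-(trimethylsilyloxy)cyclohex-1-ene
Product: 4 (S)-4-isopropylcyclohex-2-en-1-one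
Conditions: Pd(OAc)2 (10 mol %), O2 (1 atm), DMSO, rt
Reagents that add atoms: none
Why: Saegusa–Ito oxidation; the palladium enolate at C9 loses the C8 hydride, so the olefin forms on the enolised side and C7 is untouched.

Step 3
Reactants: 4 (S)-4-isopropylcyclohex-2-en-1-one
Product: 5 (2S,3S,4S)-2,3-dihydroxy-4-isopropylcyclohexan-1-one (8β,9β-diol; 7α-isopropyl)
Conditions: OsO4 (2 mol %), N-methylmorpholine N-oxide, acetone/H2O, 0 °C → rt
Reagents that add atoms: osmium tetroxide, O=[Os](=O)(=O)=O; N-methylmorpholine N-oxide, C[N+]1([O-])CCOCC1; water, O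
Why: Upjohn syn-dihydroxylation of the enone; OsO4 adds to the face anti to the adjacent C7 isopropyl group, setting C8 and C9 cis to each other and trans to isopropyl.

Step 4
Reactants: 5 (2S,3S,4S)-2,3-dihydroxy-4-isopropylcyclohexan-1-one
Product: 6 9β-hydroxy-7α-isopropyl-8β-(4-methoxybenzyloxy)cyclohexan-10-one
Conditions: 4-MeOC6H4CH2Br, Ph2BOCH2CH2NH2 (10 mol %), Ag2O, MeCN, 40 °C
Reagents that add atoms: 4-methoxybenzyl bromide, COc1ccc(CBr)cc1
Why: Diarylborinic-acid-catalysed regioselective alkylation of a cis-1,2-diol; the borinate of the diol reacts at its equatorial oxygen (C8, with isopropyl equatorial) and leaves the axial α-ketol hydroxyl; no new stereocentre.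

Step 5
Reactants: 6 9β-hydroxy-7α-isopropyl-8β-(4-methoxybenzyloxy)cyclohexan-10-one
Product: 7 7α-isopropyl-8β-(4-methoxybenzyloxy)-9β-(2-naphthylmethoxy)cyclohexan-10-one
Conditions: 2-(bromomethyl)naphthalene, Ag2O, 4 Å sieves, CH2Cl2, rt, dark
Reagents that add atoms: 2-(bromomethyl)naphthalene, BrCc1ccc2ccccc2c1
Why: Silver-oxide-mediated Williamson-type etherification under non-basic conditions, chosen because alkoxide bases would epimerise C9 or eliminate the C8 ether of this α,β-dioxygenated ketone.

Step 6
Reactants: 7 7α-isopropyl-8β-(4-methoxybenzyloxy)-9β-(2-naphthylmethoxy)cyclohexan-10-one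
Product: 9 7α-isopropyl-8β-(4-methoxybenzyloxy)-9β-(2-naphthylmethoxy)cyclohex-5-en-10-one, via lithium enolate 8 (not isolated)
Conditions: LiN(iPr)2, THF, −78 °C; then PhS(Cl)=N-t-Bu, −78 °C
Reagents that add atoms: none
Why: Kinetic deprotonation at the unhindered C5 methylene (not at the alkoxy-bearing C9), then one-pot dehydrogenation: the enolate attacks sulfur of the sulfinimidoyl chloride and syn-elimination gives the C5=C6 enone.

Step 7
Reactants: 9 7α-isopropyl-8β-(4-methoxybenzyloxy)-9β-(2-naphthylmethoxy)cyclohex-5-en-10-one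
Product: 10 7α-isopropyl-8β-(4-methoxybenzyloxy)-9β-(2-naphthylmethoxy)cyclohex-5-en-10β-ol
Conditions: NaBH4, CeCl3·7H2O, MeOH, −78 °C
Reagents that add atoms: none
Why: Luche 1,2-reduction; in the half-chair with equatorial isopropyl the C9 ether is axial and hydride adds axially and anti to it, so the new C10 hydroxyl should be pseudo-equatorial and cis to the C9 oxygen.

Step 8
Reactants: 10 7α-isopropyl-8β-(4-methoxybenzyloxy)-9β-(2-naphthylmethoxy)cyclohex-5-en-10β-ol
Product: 12 7α-isopropyl-8β-(4-methoxybenzyloxy)-9β-(2-naphthylmethoxy)cyclohex-5-en-10α-ol, via 10α-(4-nitrobenzoate) 11 (not isolated)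
Conditions: 4-O2NC6H4CO2H, PPh3, diisopropyl azodicarboxylate, THF, 0 °C → rt; then K2CO3, MeOH, rt
Reagents that add atoms: 4-nitrobenzoic acid, O=C(O)c1ccc(cc1)[N+](=O)[O-]
Why: Mitsunobu inversion (SN2 at C10 by the carboxylate, which supplies the new C10 oxygen) and methanolysis in the same flask give the α-alcohol needed as directing group; attack at the allylic terminus C6 is disfavoured by the neighbouring isopropyl group.

Step 9
Reactants: 12 7α-isopropyl-8β-(4-methoxybenzyloxy)-9β-(2-naphthylmethoxy)cyclohex-5-en-10α-ol
Product: 13 5α,6α-epoxy-7α-isopropyl-8β-(4-methoxybenzyloxy)-9β-(2-naphthylmethoxy)cyclohexan-10α-ol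
Conditions: VO(acac)2 (5 mol %), t-BuOOH, CH2Cl2, 0 °C → rt
Reagents that add atoms: tert-butyl hydroperoxide, CC(C)(C)OO
Why: Hydroxyl-directed epoxidation of a cyclic allylic alcohol; the pseudo-axial C10 hydroxyl binds the vanadium peroxide and delivers oxygen to its own (α) face, overriding the adjacent isopropyl group and setting C5 and C6.

Step 10
Reactants: 13 5α,6α-epoxy-7α-isopropyl-8β-(4-methoxybenzyloxy)-9β-(2-naphthylmethoxy)cyclohexan-10α-ol
Product: 14 5α,6α-epoxy-7α-isopropyl-8β-(4-methoxybenzyloxy)-9β-(2-naphthylmethoxy)-10α-(triethylsilyloxy)cyclohexane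
Conditions: Et3SiCl, imidazole, DMF, 0 °C → rt
Reagents that add atoms: chlorotriethylsilane, CC[Si](Cl)(CC)CC
Why: Routine silylation; the temporary C10 silyl ether keeps the C10 and C6 oxygens distinguishable after the epoxide is opened.

Step 11
Reactants: 14 5α,6α-epoxy-7α-isopropyl-8β-(4-methoxybenzyloxy)-9β-(2-naphthylmethoxy)-10α-(triethylsilyloxy)cyclohexane; 15 isopropenylmagnesium bromide
Product: 16 5β-isopropenyl-7α-isopropyl-8β-(4-methoxybenzyloxy)-9β-(2-naphthylmethoxy)-10α-(triethylsilyloxy)cyclohexan-6α-ol
Conditions: CuBr·SMe2 (20 mol %), THF, −30 → 0 °C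
Reagents that add atoms: none
Why: Copper-catalysed Grignard opening of an epoxide with inversion (Fürst–Plattner trans-diaxial opening); from the half-chair with equatorial isopropyl the diaxial product arises by attack at C5, also the carbon remote from the isopropyl group, giving 5β-isopropenyl trans to the retained 6α-hydroxyl.

Step 12
Reactants: 16 5β-isopropenyl-7α-isopropyl-8β-(4-methoxybenzyloxy)-9β-(2-naphthylmethoxy)-10α-(triethylsilyloxy)cyclohexan-6α-ol
Product: 17 6α-(tert-butyldimethylsilyloxy)-5β-isopropenyl-7α-isopropyl-8β-(4-methoxybenzyloxy)-9β-(2-naphthylmethoxy)-10α-(triethylsilyloxy)cyclohexane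
Conditions: t-BuMe2SiOTf, 2,6-lutidine, CH2Cl2, −78 → 0 °C
Reagents that add atoms: tert-butyldimethylsilyl trifluoromethanesulfonate, CC(C)(C)[Si](C)(C)OS(=O)(=O)C(F)(F)F
Why: Silyl triflate silylation of a hindered secondary alcohol; the robust C6 silyl ether is trans-1,3 to the later C10 alkoxide and so has no path for migration.

Step 13
Reactants: 17 6α-(tert-butyldimethylsilyloxy)-5β-isopropenyl-7α-isopropyl-8β-(4-methoxybenzyloxy)-9β-(2-naphthylmethoxy)-10α-(triethylsilyloxy)cyclohexane
Product: 19 6α-(tert-butyldimethylsilyloxy)-5β-isopropenyl-7α-isopropyl-8β-(4-methoxybenzyloxy)-9β-(2-naphthylmethoxy)cyclohexan-10-one, via 10α-alcohol 18 (not isolated)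
Conditions: IBX, DMSO, rt
Reagents that add atoms: none
Why: Oxidative desilylation; IBX in DMSO cleaves triethylsilyl ethers and oxidises the freed alcohol in the same flask while tert-butyldimethylsilyl ethers stay, and the near-neutral medium avoids epimerisation or conjugation of the α-isopropenyl ketone.

Step 14
Reactants: 19 6α-(tert-butyldimethylsilyloxy)-5β-isopropenyl-7α-isopropyl-8β-(4-methoxybenzyloxy)-9β-(2-naphthylmethoxy)cyclohexan-10-one; 20 vinylmagnesium bromide
Product: 21 6α-(tert-butyldimethylsilyloxy)-5β-isopropenyl-7α-isopropyl-8β-(4-methoxybenzyloxy)-9β-(2-naphthylmethoxy)-10α-vinylcyclohexan-10β-ol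
Conditions: CeCl3 (anhydrous), THF, −78 °C
Reagents that add atoms: none
Why: Organocerium 1,2-addition, which suppresses enolisation and β-elimination of the C6 silyloxy group; in the chair with equatorial C5 and C9 substituents the axial C8 ether blocks the β face, so vinyl enters from the α face, anti to both flanking groups, setting C10 with vinyl trans to isopropenyl.

Step 15
Reactants: 21 6α-(tert-butyldimethylsilyloxy)-5β-isopropenyl-7α-isopropyl-8β-(4-methoxybenzyloxy)-9β-(2-naphthylmethoxy)-10α-vinylcyclohexan-10β-ol
Product: 24 6-(tert-butyldimethylsilyloxy)-7-isopropyl-8-(4-methoxybenzyloxy)-4-methyl-9-(2-naphthylmethoxy)cyclodeca-1(10),4-dien-10-yl trifluoromethanesulfonate (4E; C2 trans to C9 across C1=C10; C6–C9 as in 21), via potassium alkoxide 22 (not isolated), via potassium enolate 23 (not isolated)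
Conditions: KH, 18-crown-6, THF, 0 °C → rt; then PhNTf2, −78 → 0 °C
Reagents that add atoms: N-phenylbis(trifluoromethanesulfonimide), O=S(=O)(N(c1ccccc1)S(=O)(=O)C(F)(F)F)C(F)(F)F
Why: KH with 18-crown-6 gives the dissociated alkoxide 22, whose [3,3] sigmatropic shift (anionic oxy-Cope rearrangement) forms C2–C3 as C5–C10 breaks and delivers enolate 23. The closest known reaction type is the anionic oxy-Cope ring expansion of trans-1,2-dialkenylcyclohexanols to (E)-cyclodec-5-enone enolates with trapping in the same flask. The ten-membered ring is closed by ring expansion, that is by scission of the C5–C10 bond of the six-membered ring within a chair-like six-centre transition state, not by end-to-end cyclisation, so no dilution is needed. No stereocentre is created: C5 and C10 become trigonal and the C6–C9 tetrad is carried through. The selectivity needed is olefin geometry; with vinyl and isopropenyl trans-diequatorial the ring bonds to C6 and C9 are both equatorial on the pericyclic chair, which makes C4=C5 E and puts C9 trans to C2 across C1=C10. The reacting chair is the ground-state chair of 21 (only isopropyl and the C8 ether axial), C8 and C9 carry ethers that cannot migrate to the alkoxide, and the C6 silyl ether is equatorial and trans-1,3 to it. The enolate is formed regiospecifically toward C1, and O-sulfonylation at low temperature before any proton transfer fixes it as triflate 24 (formally 1(10)Z because the triflate oxygen outranks C9).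

Step 16
Reactants: 24 the ten-membered enol triflate
Product: 25 (1(10)E,4E)-6-(tert-butyldimethylsilyloxy)-7-isopropyl-8-(4-methoxybenzyloxy)-4,10-dimethyl-9-(2-naphthylmethoxy)cyclodeca-1(10),4-diene (C6–C9 as in the target)
Conditions: Pd(PPh3)4 (5 mol %), Me2Zn, THF, 0 °C → rt
Reagents that add atoms: dimethylzinc, C[Zn]C
Why: Negishi coupling of an alkenyl triflate; oxidative addition to zerovalent palladium and reductive elimination go with retention, so the ring geometry at C1=C10 is kept, and room temperature avoids Cope rearrangement of the 1,5-diene.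

Step 17
Reactants: 25 the protected germacra-1(10),4-diene
Product: 26 C8 alcohol of 25 (6-silyloxy, 9-(2-naphthylmethoxy) retained)
Conditions: DDQ (1.2 equiv), CH2Cl2/pH 7 phosphate buffer, 0 °C
Reagents that add atoms: none
Why: Oxidative cleavage of the electron-rich 4-methoxybenzyl ether (benzylic hydride abstraction, hydrolysis of the oxocarbenium ion), run cold with limited oxidant because the 2-naphthylmethyl ether is oxidised more slowly.

Step 18
Reactants: 26 C8 alcohol; 27 tiglic acid
Product: 28 C8 tiglate (6-silyloxy, 9-(2-naphthylmethoxy))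
Conditions: 2,4,6-Cl3C6H2COCl, Et3N, THF, rt; then 26, DMAP, toluene, rt
Reagents that add atoms: none
Why: Yamaguchi esterification of a hindered secondary alcohol through the mixed anhydride; the tiglate is the stable E isomer and keeps its geometry.

Step 19
Reactants: 28 C8 tiglate
Product: 29 C6 alcohol (8-tiglate, 9-(2-naphthylmethoxy))
Conditions: HF·pyridine, pyridine, THF, 0 °C → rt
Reagents that add atoms: none
Why: Fluoride desilylation in a buffered, non-basic medium, which avoids acyl migration from C8 and keeps the acid level below what triggers transannular cyclisation of the diene.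

Step 20
Reactants: 29 C6 alcohol
Product: 30 (4R,5R)-4,5-epoxy C6 alcohol (8-tiglate, 9-(2-naphthylmethoxy), C1=C10 intact)
Conditions: VO(acac)2 (10 mol %), t-BuOOH, CH2Cl2, 0 °C
Reagents that add atoms: tert-butyl hydroperoxide, CC(C)(C)OO
Why: Hydroxyl-directed epoxidation, threo-selective by 1,3-allylic strain: with C6–H eclipsing the olefin toward the cis C4 methyl and C7 on the inner ring face, the C6 hydroxyl sits on the outer face of C4=C5 and delivers oxygen there, setting C4 and C5; C1=C10 has no free hydroxyl and the tiglate olefin is electron-poor.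

Step 21
Reactants: 30 4,5-epoxy C6 alcohol
Product: 31 C6 acetate (2-naphthylmethyl ether of the target)
Conditions: Ac2O, pyridine, DMAP (cat.), CH2Cl2, 0 °C → rt
Reagents that add atoms: acetic anhydride, CC(=O)OC(C)=O
Why: Base-buffered acetylation of the only free hydroxyl; the oxirane tolerates these conditions.

Step 22
Reactants: 31 C6 acetate
Product: 32 (1(10)E,4R,5R,6S,7S,8S,9R)-6-acetoxy-4,5-epoxy-9-hydroxygermacr-1(10)-en-8-yl (E)-2-methylbut-2-enoate
Conditions: DDQ, CH2Cl2/pH 7 phosphate buffer, rt
Reagents that add atoms: none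
Why: Oxidative cleavage of the 2-naphthylmethyl ether under buffered conditions that are neither acidic enough to open the oxirane transannularly nor basic enough to move the tiglate to C9; oxidant and time are kept to the minimum so that the freed allylic alcohol is not oxidised further.

## Compound list

1 | 4-isopropylcyclohexanone | CC(C)C1CCC(=O)CC1 | starting material
2 | lithium enolate of 1 | [Li+].[O-]C1=CC[C@H](C(C)C)CC1 | intermediate
3 | (R)-4-isopropyl-1-(trimethylsilyloxy)cyclohex-1-ene | C[Si](C)(C)OC1=CC[C@H](C(C)C)CC1 | intermediate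
4 | (S)-4-isopropylcyclohex-2-en-1-one | O=C1C=C[C@H](C(C)C)CC1 | intermediate
5 | (2S,3S,4S)-2,3-dihydroxy-4-isopropylcyclohexan-1-one | O[C@H]1[C@H](C(C)C)CCC(=O)[C@H]1O | intermediate
6 | 9β-hydroxy-7α-isopropyl-8β-(4-methoxybenzyloxy)cyclohexan-10-one | COc3ccc(cc3)CO[C@H]1[C@H](C(C)C)CCC(=O)[C@H]1O | intermediate
7 | 7α-isopropyl-8β-(4-methoxybenzyloxy)-9β-(2-naphthylmethoxy)cyclohexan-10-one | COc3ccc(cc3)CO[C@H]1[C@H](C(C)C)CCC(=O)[C@H]1OCc4ccc5ccccc5c4 | intermediate
8 | lithium C5(10)-enolate of 7 | COc3ccc(cc3)CO[C@H]1[C@H](C(C)C)CC=C([O-])[C@H]1OCc4ccc5ccccc5c4.[Li+] | intermediate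
9 | 7α-isopropyl-8β-(4-methoxybenzyloxy)-9β-(2-naphthylmethoxy)cyclohex-5-en-10-one | COc3ccc(cc3)CO[C@H]1[C@H](C(C)C)C=CC(=O)[C@H]1OCc4ccc5ccccc5c4 | intermediate
10 | 10β-allylic alcohol (cis to the C9 ether) | COc3ccc(cc3)CO[C@H]1[C@H](C(C)C)C=C[C@@H](O)[C@H]1OCc4ccc5ccccc5c4 | intermediate
11 | 10α-(4-nitrobenzoate) | COc3ccc(cc3)CO[C@H]1[C@H](C(C)C)C=C[C@H](OC(=O)c6ccc(cc6)[N+](=O)[O-])[C@H]1OCc4ccc5ccccc5c4 | intermediate
12 | 10α-allylic alcohol (trans to the C9 ether) | COc3ccc(cc3)CO[C@H]1[C@H](C(C)C)C=C[C@H](O)[C@H]1OCc4ccc5ccccc5c4 | intermediate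
13 | 5α,6α-epoxy 10α-alcohol | COc3ccc(cc3)CO[C@H]1[C@H](C(C)C)[C@@H]2O[C@@H]2[C@H](O)[C@H]1OCc4ccc5ccccc5c4 | intermediate
14 | 5α,6α-epoxy 10α-triethylsilyl ether | COc3ccc(cc3)CO[C@H]1[C@H](C(C)C)[C@@H]2O[C@@H]2[C@H](O[Si](CC)(CC)CC)[C@H]1OCc4ccc5ccccc5c4 | intermediate
15 | isopropenylmagnesium bromide | CC(=C)[Mg]Br | starting material
16 | 5β-isopropenyl 6α-alcohol (10α-triethylsilyloxy) | COc3ccc(cc3)CO[C@H]1[C@H](C(C)C)[C@H](O)[C@@H](C(C)=C)[C@H](O[Si](CC)(CC)CC)[C@H]1OCc4ccc5ccccc5c4 | intermediate
17 | 6α-tert-butyldimethylsilyl 10α-triethylsilyl bis-ether | COc3ccc(cc3)CO[C@H]1[C@H](C(C)C)[C@H](O[Si](C)(C)C(C)(C)C)[C@@H](C(C)=C)[C@H](O[Si](CC)(CC)CC)[C@H]1OCc4ccc5ccccc5c4 | intermediate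
18 | 10α-alcohol (6α-tert-butyldimethylsilyloxy) | COc3ccc(cc3)CO[C@H]1[C@H](C(C)C)[C@H](O[Si](C)(C)C(C)(C)C)[C@@H](C(C)=C)[C@H](O)[C@H]1OCc4ccc5ccccc5c4 | intermediate
19 | C10 ketone (5β-isopropenyl, 6α-tert-butyldimethylsilyloxy) | COc3ccc(cc3)CO[C@H]1[C@H](C(C)C)[C@H](O[Si](C)(C)C(C)(C)C)[C@@H](C(C)=C)C(=O)[C@H]1OCc4ccc5ccccc5c4 | intermediate
20 | vinylmagnesium bromide | C=C[Mg]Br | starting material
21 | trans-1-vinyl-2-isopropenylcyclohexanol (10β-OH, 10α-vinyl, 5β-isopropenyl) | COc3ccc(cc3)CO[C@H]1[C@H](C(C)C)[C@H](O[Si](C)(C)C(C)(C)C)[C@@H](C(C)=C)[C@](O)(C=C)[C@H]1OCc4ccc5ccccc5c4 | intermediate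
22 | potassium alkoxide of 21 | COc3ccc(cc3)CO[C@H]1[C@H](C(C)C)[C@H](O[Si](C)(C)C(C)(C)C)[C@@H](C(C)=C)[C@]([O-])(C=C)[C@H]1OCc4ccc5ccccc5c4.[K+] | intermediate
23 | potassium C1(10)-enolate of the ten-membered ring | COc3ccc(cc3)CO[C@H]1[C@H](C(C)C)[C@H](O[Si](C)(C)C(C)(C)C)/C=C(\C)CC/C=C(\[O-])[C@H]1OCc4ccc5ccccc5c4.[K+] | intermediate
24 | ten-membered enol triflate (4E; C2 trans to C9 across C1=C10) | COc3ccc(cc3)CO[C@H]1[C@H](C(C)C)[C@H](O[Si](C)(C)C(C)(C)C)/C=C(\C)CC/C=C(\OS(=O)(=O)C(F)(F)F)[C@H]1OCc4ccc5ccccc5c4 | intermediate
25 | protected (1(10)E,4E)-germacra-1(10),4-diene (6-OTBS, 8-OPMB, 9-ONAP) | COc3ccc(cc3)CO[C@H]1[C@H](C(C)C)[C@H](O[Si](C)(C)C(C)(C)C)/C=C(\C)CC/C=C(\C)[C@H]1OCc4ccc5ccccc5c4 | intermediate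
26 | C8 alcohol | O[C@H]1[C@H](C(C)C)[C@H](O[Si](C)(C)C(C)(C)C)/C=C(\C)CC/C=C(\C)[C@H]1OCc4ccc5ccccc5c4 | intermediate
27 | tiglic acid | C/C=C(\C)C(=O)O | starting material
28 | C8 tiglate | C/C=C(\C)C(=O)O[C@H]1[C@H](C(C)C)[C@H](O[Si](C)(C)C(C)(C)C)/C=C(\C)CC/C=C(\C)[C@H]1OCc4ccc5ccccc5c4 | intermediate
29 | C6 alcohol (8-tiglate) | C/C=C(\C)C(=O)O[C@H]1[C@H](C(C)C)[C@H](O)/C=C(\C)CC/C=C(\C)[C@H]1OCc4ccc5ccccc5c4 | intermediate
30 | (4R,5R)-4,5-epoxy C6 alcohol | C/C=C(\C)C(=O)O[C@H]1[C@H](C(C)C)[C@H](O)[C@H]2O[C@]2(C)CC/C=C(\C)[C@H]1OCc4ccc5ccccc5c4 | intermediate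
31 | C6 acetate, 9-O-(2-naphthylmethyl) ether of the target | C/C=C(\C)C(=O)O[C@H]1[C@H](C(C)C)[C@H](OC(C)=O)[C@H]2O[C@]2(C)CC/C=C(\C)[C@H]1OCc4ccc5ccccc5c4 | intermediate
32 | (1(10)E,4R,5R,6S,7S,8S,9R)-6-acetoxy-4,5-epoxy-9-hydroxygermacr-1(10)-en-8-yl tiglate | C/C=C(\C)C(=O)O[C@H]1[C@H](C(C)C)[C@H](OC(C)=O)[C@H]2O[C@]2(C)CC/C=C(\C)[C@H]1O | target

## Step count and uncertain steps

Total step count: 22. Longest linear sequence: 22 steps (from 1).

**Step 15 (key step).** The most likely failure is proton transfer within enolate 23 during the warm phase, which moves the enolate toward C9 and is followed by β-elimination of the C8 ether, or triflation too slow to outrun it. Fallback: from 21, run the rearrangement, quench with buffer and isolate the (E)-cyclodec-5-en-10-one F5. Then deprotonate kinetically at the C1 methylene with KN(SiMe3)2 at −78 °C in the presence of N-(5-chloro-2-pyridyl)bis(trifluoromethanesulfonimide), returning to 24. The geometry of this re-formed enolate is less certain than that from the rearrangement and would have to be confirmed.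

**Step 4.** Poor discrimination between the two hydroxyls, or degradation of the α-ketol (epimerisation at C9, loss of the C8 oxygen) under the silver and borinate conditions. Fallback: from 5, form the 4-methoxybenzylidene acetal F1 (4-MeOC6H4CH(OMe)2, pyridinium p-toluenesulfonate) and dehydrogenate as in step 6 to enone acetal F2. Reduce and open in one operation with iBu2AlH to 8β-(4-methoxybenzyloxy)-9β,10β-diol F3; the aluminium alkoxide at C10 directs cleavage of the neighbouring C9–O acetal bond and the hindered C8 oxygen keeps the benzyl group. Reoxidise the allylic C10 alcohol with MnO2 to hydroxy enone F4, and etherify C9 as in step 5, returning to 9.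

**Step 11.** Slow or misdirected opening, because the nucleophile approaches C5 syn-axial to the C9 ether, with elimination or attack at C6 taking over. Fallback: from 14, open with the slimmer lithium (trimethylsilyl)acetylide and BF3·OEt2 to 5β-alkynyl alcohol F6, remove the C-silyl group (K2CO3, MeOH) to terminal alkyne F7, and convert the ethynyl group into isopropenyl by zirconium-catalysed methylalumination (Me3Al, Cp2ZrCl2) and protonolysis, returning to 16.

**Step 17.** Insufficient rate difference between the two benzyl-type ethers toward DDQ, giving loss of the C9 ether as well. Fallback: move the cleavage to the triflate stage, where the deactivated C1=C10 olefin tolerates the acidic oxidant (NH4)2Ce(NO3)6, which is known to discriminate the two ethers. From 24 this gives C8 alcohol F8, Yamaguchi esterification with 27 gives tiglate triflate F9, and Negishi methylation as in step 16 returns to 28.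

**Step 20.** Transannular attack of C1=C10 on the vanadium-activated oxirane, or competing oxidation at the electron-rich C1=C10 olefin. Fallback: epoxidise while C1=C10 is still the electron-poor enol triflate. From 24 go through F8 and F9 as above, desilylate (HF·pyridine) to C6 alcohol F10, epoxidise with VO(acac)2/t-BuOOH to epoxy triflate F11, and methylate with Me2Zn and Pd(PPh3)4, returning to 30.

## Further compounds

F1 | step 4 | 8β,9β-O-(4-methoxybenzylidene) acetal of 5 (acetal carbon as a mixture) | COc3ccc(cc3)C2O[C@H]1[C@H](C(C)C)CCC(=O)[C@H]1O2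
F2 | step 4 | 8β,9β-O-(4-methoxybenzylidene)-7α-isopropylcyclohex-5-en-10-one | COc3ccc(cc3)C2O[C@H]1[C@H](C(C)C)C=CC(=O)[C@H]1O2
F3 | step 4 | 7α-isopropyl-8β-(4-methoxybenzyloxy)cyclohex-5-ene-9β,10β-diol | COc3ccc(cc3)CO[C@H]1[C@H](C(C)C)C=C[C@@H](O)[C@H]1O
F4 | step 4 | 9β-hydroxy-7α-isopropyl-8β-(4-methoxybenzyloxy)cyclohex-5-en-10-one | COc3ccc(cc3)CO[C@H]1[C@H](C(C)C)C=CC(=O)[C@H]1O
F5 | step 15 | (4E)-6-(tert-butyldimethylsilyloxy)-7-isopropyl-8-(4-methoxybenzyloxy)-4-methyl-9-(2-naphthylmethoxy)cyclodec-4-en-10-one | COc3ccc(cc3)CO[C@H]1[C@H](C(C)C)[C@H](O[Si](C)(C)C(C)(C)C)/C=C(\C)CCCC(=O)[C@H]1OCc4ccc5ccccc5c4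
F6 | step 11 | 5β-(trimethylsilylethynyl) 6α-alcohol (10α-triethylsilyloxy) | COc3ccc(cc3)CO[C@H]1[C@H](C(C)C)[C@H](O)[C@@H](C#C[Si](C)(C)C)[C@H](O[Si](CC)(CC)CC)[C@H]1OCc4ccc5ccccc5c4
F7 | step 11 | 5β-ethynyl 6α-alcohol (10α-triethylsilyloxy) | COc3ccc(cc3)CO[C@H]1[C@H](C(C)C)[C@H](O)[C@@H](C#C)[C@H](O[Si](CC)(CC)CC)[C@H]1OCc4ccc5ccccc5c4
F8 | step 17 | C8 alcohol of enol triflate 24 | O[C@H]1[C@H](C(C)C)[C@H](O[Si](C)(C)C(C)(C)C)/C=C(\C)CC/C=C(\OS(=O)(=O)C(F)(F)F)[C@H]1OCc4ccc5ccccc5c4
F9 | step 17 | C8 tiglate of the enol triflate | C/C=C(\C)C(=O)O[C@H]1[C@H](C(C)C)[C@H](O[Si](C)(C)C(C)(C)C)/C=C(\C)CC/C=C(\OS(=O)(=O)C(F)(F)F)[C@H]1OCc4ccc5ccccc5c4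
F10 | step 20 | C6 alcohol of the tiglate enol triflate | C/C=C(\C)C(=O)O[C@H]1[C@H](C(C)C)[C@H](O)/C=C(\C)CC/C=C(\OS(=O)(=O)C(F)(F)F)[C@H]1OCc4ccc5ccccc5c4
F11 | step 20 | (4R,5R)-4,5-epoxy C6 alcohol of the tiglate enol triflate | C/C=C(\C)C(=O)O[C@H]1[C@H](C(C)C)[C@H](O)[C@H]2O[C@]2(C)CC/C=C(\OS(=O)(=O)C(F)(F)F)[C@H]1OCc4ccc5ccccc5c4
A1 | alternative 1 | seco-dialdehyde (C8 aldehyde, C9 enal; 6-acetoxy-4,5-epoxy) | O=C[C@H](C(C)C)[C@H](OC(C)=O)[C@H]2O[C@]2(C)CC/C=C(\C)C=O
A2 | alternative 1 | 8-O-destigloyl target (C8,C9-diol) | O[C@H]1[C@H](C(C)C)[C@H](OC(C)=O)[C@H]2O[C@]2(C)CC/C=C(\C)[C@H]1O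
A3 | alternative 2 | trans-fused hexalin 1,3-diene (C6 OH, C8 OTES, C9 OTBS) | CC[Si](CC)(CC)O[C@H]1[C@H](C(C)C)[C@H](O)[C@H]2C(C)=CC=C[C@]2(C)[C@H]1O[Si](C)(C)C(C)(C)C
A4 | alternative 2 | (1(10)E,2Z,4E)-germacratriene (C6 OH, C8 OTES, C9 OTBS) | CC[Si](CC)(CC)O[C@H]1[C@H](C(C)C)[C@H](O)/C=C(\C)/C=C\C=C(/C)[C@H]1O[Si](C)(C)C(C)(C)C
A5 | alternative 3 | C1,C6-epoxy octalin-10-one (C4/C5 acetonide, C8 OPMB, C9 OTBS) | COc5ccc(cc5)CO[C@H]1[C@H](C(C)C)[C@]23O[C@]2(CC[C@@]4(C)OC(C)(C)O[C@@H]34)C(=O)[C@H]1O[Si](C)(C)C(C)(C)C
A6 | alternative 3 | cyclodec-1(10)-yn-6-one (C4/C5 acetonide, C8 OPMB, C9 OTBS) | COc5ccc(cc5)CO[C@H]1[C@H](C(C)C)C(=O)[C@@H]2OC(C)(C)O[C@]2(C)CCC#C[C@H]1O[Si](C)(C)C(C)(C)C
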